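**Plan**
1. Retrosynthesis: cut the O–Si bond at O6; then, in one stroke, the aryl–acyl bond C3–C3a together with the two C–O bonds of a menthone ketal that ties the C2 hydroxyl and the C3 acyl carbon into a 1,3-dioxolan-4-one; then C2–C1' (farnesyl), C2–OAr and the spiroketal.
2. Enabling feature: C2 carries two oxygens next to the C3 carbonyl, so O1–C2(OH)–C3(=O) is the aryl hemiketal of an α-keto acid. Held as a dioxolanone, its lactone carbonyl (C3) lies five atoms from C3a, the benzene carbon ortho to O1 and para to O6, where a bromine allows metalation.
3. Forward: the temporary dioxolanone ring is made first, then brominated and joined to the aryl ether; the farnesyl chain follows by enolate alkylation. The furanone ring closes last by anionic acylation, which also expels the auxiliary and frees the hemiketal OH.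
4. Stereochemistry: the only stereocentre, C2 (R), is set in the alkylation by the spiro-menthane from menthone and is kept in the ring closure because no bond to C2 is touched. Both alkenes arrive with (2E,6E)-farnesyl bromide.

Key step: step 6

Assumption: the hemiketal carbon C2 keeps its configuration in neutral or weakly acidic aprotic media; it can be lost only by opening to the open-chain 1,2-diketone, which base promotes, so the free hemiketal is never exposed to base.

Step 1
Reactants: 1 menthone [trans-2-isopropyl-5-methylcyclohexan-1-one], using the enantiomer that gives (3S)-10 in step 5; 2 trimethylsilyl 2-[(trimethylsilyl)oxy]acetate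
Product: 3 trans-6-isopropyl-9-methyl-1,4-dioxaspiro[4.5]decan-2-one
Conditions: Me3SiOTf (5 mol %), CH2Cl2, −78 → −20 °C; pyridine; chromatography (removes the O4-equatorial spiro-epimer)
Reagents that add atoms: none
Why: Lewis-acid-catalysed silyl-transfer ketalisation of a ketone with a bis-silylated α-hydroxy acid should give the spiro-1,3-dioxolan-4-one without epimerising C2 of menthone; the spiro carbon is the only new stereocentre, both epimers are expected, and the one with ether oxygen O4 axial on the chair is carried on while the other can be re-equilibrated with the same catalyst.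

Step 2
Reactants: 3
Product: 4 3-bromo-6-isopropyl-9-methyl-1,4-dioxaspiro[4.5]decan-2-one (spiro centre and menthane ring as in 3; both C3 epimers)
Conditions: NBS, AIBN (cat.), PhCF3, 80 °C; used crude
Reagents that add atoms: N-bromosuccinimide, O=C1CCC(=O)N1Br
Why: Wohl–Ziegler radical bromination should go at C3 because the radical there is captodative (lactone carbonyl plus ether oxygen), as in brominations of other glycolic acid ketals; the C3 centre forms as a mixture, which does not matter because it is flattened in step 5.

Step 3
Reactants: 5 4-bromoresorcinol (4-bromobenzene-1,3-diol)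
Product: 6 2-bromo-5-[(triisopropylsilyl)oxy]phenol
Conditions: i-Pr3SiCl (1.0 equiv), imidazole, CH2Cl2, 0 °C
Reagents that add atoms: chlorotriisopropylsilane, CC(C)[Si](Cl)(C(C)C)C(C)C
Why: Silylation with a bulky silyl chloride should pick the hydroxyl para to bromine, since the other hydroxyl is flanked by the ortho bromine and hydrogen-bonded to it; no stereocentre is formed.

Step 4
Reactants: 4; 6
Product: 7 3-{2-bromo-5-[(triisopropylsilyl)oxy]phenoxy}-6-isopropyl-9-methyl-1,4-dioxaspiro[4.5]decan-2-one (both C3 epimers)
Conditions: K2CO3, MeCN, 0 °C → rt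
Reagents that add atoms: none
Why: Williamson-type O-alkylation of the phenoxide by an α-bromo ether that is also an α-bromo lactone, a very reactive SN2 electrophile, should outrun attack at the lactone carbonyl; both C3 epimers serve.

Step 5
Reactants: 7; 8 (2E,6E)-farnesyl bromide
Product: 10 (3S)-3-{2-bromo-5-[(triisopropylsilyl)oxy]phenoxy}-6-isopropyl-9-methyl-3-[(2E,6E)-3,7,11-trimethyldodeca-2,6,10-trien-1-yl]-1,4-dioxaspiro[4.5]decan-2-one, via lithium enolate 9 (not isolated)
Conditions: LiN(i-Pr)2, THF, −78 °C; then 8, DMPU, −78 → −45 °C; chromatography (removes any C3 epimer)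
Reagents that add atoms: none
Why: Alkylation of a chiral 1,3-dioxolan-4-one enolate (self-regeneration-of-stereocentres type) with a primary allylic bromide: deprotonation flattens C3 so both epimers of 7 converge on enolate 9, whose face on the side of the isopropyl-bearing carbon C6 is screened, so 8 should enter from the face flanked by the C10 methylene and, with the appropriate enantiomer of menthone, set C3 as S (the future 2R), while SN2 attack at the primary carbon keeps the chain linear and both alkenes E.

Step 6
Reactants: 10
Product: 14 (2R)-2-hydroxy-6-[(triisopropylsilyl)oxy]-2-[(2E,6E)-3,7,11-trimethyldodeca-2,6,10-trien-1-yl]-1-benzofuran-3(2H)-one, via aryllithium 11 (not isolated), via lithium alkoxide 12 (not isolated), via hemiorthoester 13 (not isolated)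
Conditions: t-BuLi (2.1 equiv), THF/Et2O/pentane, −100 °C; then AcOH in THF, −100 °C → rt; pH 7 buffer
Reagents that add atoms: none
Why: Bromine–lithium exchange at the carbon ortho to the aryl ether oxygen gives aryllithium 11, which adds to the lactone carbonyl to form the aryl–C3 bond; the lithium alkoxide 12 is protonated cold to hemiorthoester 13, which on warming expels the ketal oxygen to give the C3 ketone and then loses menthone, leaving the free C2 hydroxyl. The closest known reaction types are the Parham cyclisation of 2-haloaryloxy esters and amides to benzofuran-3(2H)-ones and the mono-addition of organolithiums to 1,3-dioxolan-4-ones that gives α-hydroxy ketones. The furanone ring closes in an anionic 5-exo-trig mode. The only new stereocentre, the carbinol carbon of 12 and 13, is transient and forced cis by the fusion of the two five-membered rings, and the C2 configuration from step 5 is carried over because no bond to C2 is made or broken. The step needs exchange to beat direct addition of t-BuLi to the lactone, which the fast exchange of an aryl bromide next to an ether oxygen at −100 °C and the fully substituted carbon beside the carbonyl should secure. It also needs the hemiketal never to meet base, which the acid quench before collapse of 12 should secure, since alkoxide-triggered opening to the 1,2-diketone would erase C2.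

Step 7
Reactants: 14
Product: 15 (2R)-2,6-dihydroxy-2-[(2E,6E)-3,7,11-trimethyldodeca-2,6,10-trien-1-yl]-1-benzofuran-3(2H)-one (target)
Conditions: HF·pyridine, pyridine, THF, 0 °C
Reagents that add atoms: none
Why: Fluoride cleavage of an aryl silyl ether under buffered, weakly acidic conditions breaks only the Si–O bond, so the hemiketal carbon, the aryl ketone and the trisubstituted alkenes should be untouched and C2 is not exposed to base.

**Compound list**
1 | menthone, trans-2-isopropyl-5-methylcyclohexan-1-one (enantiopure; menthane stereocentres, including the later spiro centre, left unspecified in the SMILES here and below) | CC1CCC(C(C)C)C(=O)C1 | starting material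
2 | trimethylsilyl 2-[(trimethylsilyl)oxy]acetate | C[Si](C)(C)OCC(=O)O[Si](C)(C)C | starting material
3 | trans-6-isopropyl-9-methyl-1,4-dioxaspiro[4.5]decan-2-one (O4 axial, isopropyl and methyl equatorial) | CC1CCC(C(C)C)C2(C1)OCC(=O)O2 | intermediate
4 | 3-bromo derivative of 3, spiro centre unchanged in space, both C3 epimers | CC1CCC(C(C)C)C2(C1)OC(Br)C(=O)O2 | intermediate
5 | 4-bromoresorcinol | Oc1ccc(Br)c(O)c1 | starting material
6 | 2-bromo-5-[(triisopropylsilyl)oxy]phenol | Oc1cc(O[Si](C(C)C)(C(C)C)C(C)C)ccc1Br | intermediate
7 | 3-{2-bromo-5-[(triisopropylsilyl)oxy]phenoxy}-6-isopropyl-9-methyl-1,4-dioxaspiro[4.5]decan-2-one, spiro centre and menthane ring as in 3, both C3 epimers | CC1CCC(C(C)C)C2(C1)OC(Oc3cc(O[Si](C(C)C)(C(C)C)C(C)C)ccc3Br)C(=O)O2 | intermediate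
8 | (2E,6E)-farnesyl bromide | BrC/C=C(\C)CC/C=C(\C)CCC=C(C)C | starting material
9 | lithium enolate of 7 (C3=C2 enolate, OLi on C2) | CC1CCC(C(C)C)C2(C1)OC(Oc3cc(O[Si](C(C)C)(C(C)C)C(C)C)ccc3Br)=C(O[Li])O2 | intermediate
10 | (3S)-3-{2-bromo-5-[(triisopropylsilyl)oxy]phenoxy}-6-isopropyl-9-methyl-3-[(2E,6E)-3,7,11-trimethyldodeca-2,6,10-trien-1-yl]-1,4-dioxaspiro[4.5]decan-2-one (spiro centre and menthane ring as in 3; farnesyl on the face of the C10 methylene, aryloxy on the face of C6) | CC1CCC(C(C)C)C2(C1)O[C@](C/C=C(\C)CC/C=C(\C)CCC=C(C)C)(Oc3cc(O[Si](C(C)C)(C(C)C)C(C)C)ccc3Br)C(=O)O2 | intermediate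
11 | aryllithium from 10 (lithium in place of bromine) | CC1CCC(C(C)C)C2(C1)O[C@](C/C=C(\C)CC/C=C(\C)CCC=C(C)C)(Oc3cc(O[Si](C(C)C)(C(C)C)C(C)C)ccc3[Li])C(=O)O2 | intermediate
12 | lithium alkoxide of the tetrahedral adduct: cis-fused 2,3-dihydrobenzofuran whose C2–O and C3–O are bridged by the menthane spiro carbon (1,3-dioxolane ring), C3 bearing OLi, C2 as in 10 | CC1CCC(C(C)C)C2(C1)O[C@]3(C/C=C(\C)CC/C=C(\C)CCC=C(C)C)Oc4cc(O[Si](C(C)C)(C(C)C)C(C)C)ccc4[C@]3(O[Li])O2 | intermediate
13 | hemiorthoester, the protonated form of 12 (OH in place of OLi) | CC1CCC(C(C)C)C2(C1)O[C@]3(C/C=C(\C)CC/C=C(\C)CCC=C(C)C)Oc4cc(O[Si](C(C)C)(C(C)C)C(C)C)ccc4[C@]3(O)O2 | intermediate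
14 | (2R)-2-hydroxy-6-[(triisopropylsilyl)oxy]-2-[(2E,6E)-3,7,11-trimethyldodeca-2,6,10-trien-1-yl]-1-benzofuran-3(2H)-one | CC(C)=CCC/C(C)=C/CC/C(C)=C/C[C@@]1(O)Oc2cc(O[Si](C(C)C)(C(C)C)C(C)C)ccc2C1=O | intermediate
15 | (2R)-2,6-dihydroxy-2-[(2E,6E)-3,7,11-trimethyldodeca-2,6,10-trien-1-yl]-1-benzofuran-3(2H)-one | CC(C)=CCC/C(C)=C/CC/C(C)=C/C[C@@]1(O)Oc2cc(O)ccc2C1=O | target

Total step count: 7. Longest linear sequence: 6 (steps 1, 2, 4, 5, 6, 7).

**Steps most likely to fail**

Step 6. What may go wrong: collapse of lithium alkoxide 12 before the quench, followed by ring–chain equilibration of the hemiketal alkoxide (loss of C2 configuration), or addition of the alkyllithium to the lactone instead of exchange. Fallback from 10: Miyaura borylation (bis(pinacolato)diboron, Pd(dppf)Cl2, KOAc, dioxane, 80 °C) should give the aryl pinacol boronate F1. With [Rh(OH)(cod)]2 (cat., a hydroxo complex of monovalent rhodium) in dioxane/H2O the aryl group should pass to rhodium and add to the lactone carbonyl in a near-neutral medium (intramolecular acylation of an organorhodium by an ester). Hydrolysis with loss of menthone returns to the route at 14.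

Step 5. What may go wrong: fragmentation or self-condensation of the doubly oxygenated lactone enolate before C-alkylation, and incomplete discrimination between its two faces. Fallback from 7 through enolate 9: trapping with Me3SiCl at −78 °C should give the silyl ketene acetal F2. Allylation of F2 with (2E,6E)-farnesyl methyl carbonate F3 (from commercial (2E,6E)-farnesol, methyl chloroformate and pyridine) under Pd(PPh3)4 catalysis (zerovalent palladium, Tsuji–Trost allylation of a ketene silyl acetal, THF, 0 °C) should form the C–C bond at the unsubstituted allyl terminus. The bulky π-allyl electrophile should meet the enolate on its open face at low temperature; the route is rejoined at 10.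

Step 7. What may go wrong: erosion of configurational purity of the free hemiketal during fluoride treatment through ring–chain tautomerism, or a benzilic-type rearrangement of the opened form. Fallback from 10: the silyl group is removed first, while C2 is still a stable ketal (Bu4NF/AcOH, THF, 0 °C), to give the phenol F4. Deprotonation of F4 with MeLi (1.0 equiv, −78 °C) followed by the exchange, ring closure and cold acid quench of step 6 should then give 15 directly, so the free hemiketal never meets fluoride.

**Further compounds**
F1 | step 6 | aryl pinacol boronate from 10 (4,4,5,5-tetramethyl-1,3,2-dioxaborolan-2-yl in place of bromine) | CC1CCC(C(C)C)C2(C1)O[C@](C/C=C(\C)CC/C=C(\C)CCC=C(C)C)(Oc3cc(O[Si](C(C)C)(C(C)C)C(C)C)ccc3B4OC(C)(C)C(C)(C)O4)C(=O)O2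
F2 | step 5 | trimethylsilyl ketene acetal of 7 (OSiMe3 on C2, C2=C3 double bond) | CC1CCC(C(C)C)C2(C1)OC(Oc3cc(O[Si](C(C)C)(C(C)C)C(C)C)ccc3Br)=C(O[Si](C)(C)C)O2
F3 | step 5 | (2E,6E)-farnesyl methyl carbonate | COC(=O)OC/C=C(\C)CC/C=C(\C)CCC=C(C)C
F4 | step 7 | phenol from 10 (free OH in place of the silyl ether) | CC1CCC(C(C)C)C2(C1)O[C@](C/C=C(\C)CC/C=C(\C)CCC=C(C)C)(Oc3cc(O)ccc3Br)C(=O)O2
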